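**Assumptions.** (±)-Lavandulol, 5-methoxyresorcinol and 2-hydroxy-4-methoxybenzaldehyde are taken as the purchased starting materials. "Lavandulyl" means 5-methyl-2-(prop-1-en-2-yl)hex-4-en-1-yl; MOM = methoxymethyl; MTM = methylthiomethyl. The lipase preference in step 1 and the catalyst antipode in step 9 are given from memory and should be confirmed by optical rotation and chiral GC/HPLC before scale-up.

**Retrosynthetic overview**
1. Target 20 comes from spiro-dithiane flavan 19 by one alkylative hydrolysis that unmasks the C4 ketone and the 2'-OH (MTM ether) together.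
2. Ring C is closed last, at O1–C2, by intramolecular Mitsunobu etherification of carbinol 18 with inversion.
3. Key C3–C4 bond: the ring-A aldehyde carbon is used as an acyl anion (lithiated 2-aryl-1,3-dithiane, as the unprotected trianion 17) and opens the enantiopure ring-B epoxide 16 at its CH2 carbon.
4. Ring-A fragment 12 comes from 5-methoxyresorcinol bis-MOM ether by two directed ortho-lithiations ((S)-lavandulyl iodide, then DMF) and ZnBr2/propane-1,3-dithiol.
5. Stereocentres: C2'' from lipase-resolved (S)-lavandulol; C2 from the (S)-epoxide (kinetic resolution), carried to the (R)-carbinol and inverted to (S).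

**Step 1**
Reactants: 1 (±)-lavandulol
Product: 2 (S)-lavandulol
Conditions: Candida antarctica lipase B (immobilised), vinyl acetate (1.0 equiv), hexane, 25 °C, stopped at ca. 75–80 % conversion; chromatography
Reagents that add atoms: none
Why: Lipase-catalysed kinetic resolution by transesterification, in which the (R)-alcohol is acetylated faster, so the unreacted (S)-(+)-alcohol reaches ≥97 % ee at high conversion (modest selectivity, ca. 20 % yield); this sets the side-chain stereocentre.

**Step 2**
Reactants: 2 (S)-lavandulol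
Product: 3 (S)-lavandulyl iodide
Conditions: I2, PPh3, imidazole, CH2Cl2, 0 °C → rt
Reagents that add atoms: iodine, II
Why: Appel-type iodination by SN2 displacement of the alkoxyphosphonium at the primary carbon, which leaves the adjacent stereocentre untouched.

**Step 3**
Reactants: 4 5-methoxyresorcinol
Product: 5 1-methoxy-3,5-bis(methoxymethoxy)benzene
Conditions: MOMCl (2.5 equiv), i-Pr2NEt, CH2Cl2, 0 °C → rt
Reagents that add atoms: chloromethyl methyl ether, COCCl
Why: Standard phenol O-alkylation that installs two strong ortho-directing groups for the lithiations that follow.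

**Step 4**
Reactants: 5 1-methoxy-3,5-bis(methoxymethoxy)benzene; 3 (S)-lavandulyl iodide
Product: 7 5-methoxy-1,3-bis(methoxymethoxy)-2-[(2R)-lavandulyl]benzene, via aryllithium 6 (not isolated)
Conditions: 5 (1.5 equiv), n-BuLi (1.5 equiv), THF, 0 °C, 1 h; then 3 (1.0 equiv), DMPU, −20 °C → rt
Reagents that add atoms: none
Why: Directed ortho-metalation at the carbon flanked by both OMOM groups, then SN2 alkylation of the aryllithium at the primary iodide; the stereocentre is beta to the reacting carbon and is unchanged in space (its CIP label becomes R because CH2Ar ranks below isopropenyl).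

**Step 5**
Reactants: 7 5-methoxy-1,3-bis(methoxymethoxy)-2-[(2R)-lavandulyl]benzene
Product: 10 6-methoxy-2,4-bis(methoxymethoxy)-3-[(2R)-lavandulyl]benzaldehyde, via aryllithium 8 (not isolated), via lithium hemiaminal alkoxide 9 (not isolated)
Conditions: n-BuLi, TMEDA, THF, −20 → 0 °C; DMF, 0 °C → rt; H2O
Reagents that add atoms: N,N-dimethylformamide, CN(C)C=O
Why: A second directed ortho-metalation at the only ring C–H flanked by OMOM and OMe (the two such positions are equivalent), followed by formylation with DMF, places the future C4 carbon in the right position.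

**Step 6**
Reactants: 10 6-methoxy-2,4-bis(methoxymethoxy)-3-[(2R)-lavandulyl]benzaldehyde
Product: 12 4-(1,3-dithian-2-yl)-5-methoxy-2-[(2R)-lavandulyl]benzene-1,3-diol, via bis-MOM dithiane 11 (not isolated)
Conditions: HS(CH2)3SH (5 equiv), ZnBr2 (3 equiv), CH2Cl2, 0 °C → rt
Reagents that add atoms: propane-1,3-dithiol, SCCCS
Why: Zinc-halide-promoted dithioacetalisation of the aldehyde, then in the same pot ZnBr2/thiol cleavage of both aryl MOM ethers, using a Lewis acid too mild to cyclise the phenol onto the lavandulyl alkenes.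

**Step 7**
Reactants: 13 2-hydroxy-4-methoxybenzaldehyde
Product: 14 4-methoxy-2-[(methylsulfanyl)methoxy]benzaldehyde
Conditions: NaH, DMF, 0 °C; MeSCH2Cl, rt
Reagents that add atoms: chloromethyl methyl sulfide, CSCCl
Why: Williamson alkylation of the phenoxide gives an MTM ether that survives ylides, organolithiums and Mitsunobu conditions and is later cleaved by the same reagent that opens the dithiane.

**Step 8**
Reactants: 14 4-methoxy-2-[(methylsulfanyl)methoxy]benzaldehyde
Product: 15 rac-2-{4-methoxy-2-[(methylsulfanyl)methoxy]phenyl}oxirane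
Conditions: Me3S+ I−, NaH, DMSO/THF, 0 °C → rt; purify on Et3N-deactivated silica
Reagents that add atoms: trimethylsulfonium iodide, C[S+](C)C.[I-]
Why: Corey–Chaykovsky methylene transfer from dimethylsulfonium methylide converts the aldehyde directly into the terminal epoxide (racemic).

**Step 9**
Reactants: 15 rac-2-{4-methoxy-2-[(methylsulfanyl)methoxy]phenyl}oxirane
Product: 16 (2S)-2-{4-methoxy-2-[(methylsulfanyl)methoxy]phenyl}oxirane
Conditions: (S,S)-Co(salen)(OAc) (1 mol %; trivalent cobalt; salen = N,N'-bis(3,5-di-tert-butylsalicylidene)cyclohexane-1,2-diamine dianion), H2O (0.6 equiv), THF, 0 °C → rt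
Reagents that add atoms: none
Why: Jacobsen hydrolytic kinetic resolution, in which the (S,S)-catalyst hydrates the (R)-epoxide to its diol and leaves the (S)-epoxide, the source of the C2 stereocentre.

**Step 10 (key step)**
Reactants: 12 4-(1,3-dithian-2-yl)-5-methoxy-2-[(2R)-lavandulyl]benzene-1,3-diol; 16 (2S)-2-{4-methoxy-2-[(methylsulfanyl)methoxy]phenyl}oxirane
Product: 18 (1R)-2-{2-[2,4-dihydroxy-6-methoxy-3-((2R)-lavandulyl)phenyl]-1,3-dithian-2-yl}-1-{4-methoxy-2-[(methylsulfanyl)methoxy]phenyl}ethan-1-ol, via trilithio dithiane 17 (not isolated)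
Conditions: 12, n-BuLi (3.1 equiv), TMEDA, THF, −30 → 0 °C; then 16 (1.1 equiv), DMPU, −78 → 0 °C; H2O
Reagents that add atoms: none
Why: Proposed new method: two equivalents of base make the lithium phenoxides and the third removes the dithiane C–H (still the most acidic remaining proton, stabilised by two sulfurs) to give an acyl anion equivalent that attacks the unhindered CH2 of the epoxide, so the carbonyl carbon (C4) is joined to a carbon (C3) that is itself electrophilic and the benzylic C–O stereocentre is carried over untouched ((S)-epoxide gives the (R)-carbinol by label change only); the closest known reaction type is the Corey–Seebach opening of terminal epoxides by lithiated 2-aryl-1,3-dithianes, including the O,C-dianion of 2-(2-hydroxyphenyl)-1,3-dithiane, extended here to a trianion so that no phenol protection is needed.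

**Step 11**
Reactants: 18 (1R)-carbinol
Product: 19 (2S)-5-methoxy-2-{4-methoxy-2-[(methylsulfanyl)methoxy]phenyl}-8-[(2R)-lavandulyl]-2,3-dihydrospiro[chromene-4,2'-[1,3]dithian]-7-ol
Conditions: PPh3, DIAD, THF (0.01 M), 0 °C → rt
Reagents that add atoms: none
Why: Intramolecular Mitsunobu etherification, in which the ortho-phenol displaces the activated (R)-carbinol in an SN2 sense through a six-membered transition state and inverts it to (2S); with the ketone still masked there is no E1cB route to a chalcone, and high dilution keeps the distal 7-OH from reacting.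

**Step 12**
Reactants: 19 (2S)-spiro-dithiane flavan
Product: 20 (2S)-7-hydroxy-2-(2-hydroxy-4-methoxyphenyl)-5-methoxy-8-[(2R)-lavandulyl]-2,3-dihydro-4H-chromen-4-one (target)
Conditions: MeI (20 equiv), CaCO3, MeCN/H2O 9:1, 40 °C
Reagents that add atoms: water, O
Why: Alkylative hydrolysis, in which S-methylation turns both the dithiane and the MTM O,S-acetal into sulfonium leaving groups that water displaces, releasing the C4 ketone and the 2'-phenol in one near-neutral, non-oxidising operation that spares the alkenes, the phenols and C2.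

**Compound list**
1 | (±)-lavandulol, rac-5-methyl-2-(prop-1-en-2-yl)hex-4-en-1-ol | C=C(C)C(CC=C(C)C)CO | starting material
2 | (S)-lavandulol, (2S)-5-methyl-2-(prop-1-en-2-yl)hex-4-en-1-ol | C=C(C)[C@H](CC=C(C)C)CO | intermediate
3 | (S)-lavandulyl iodide, (3S)-3-(iodomethyl)-2,6-dimethylhepta-1,5-diene | C=C(C)[C@H](CC=C(C)C)CI | intermediate
4 | 5-methoxyresorcinol (5-methoxybenzene-1,3-diol) | COc1cc(O)cc(O)c1 | starting material
5 | 1-methoxy-3,5-bis(methoxymethoxy)benzene | COCOc1cc(OC)cc(OCOC)c1 | intermediate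
6 | [4-methoxy-2,6-bis(methoxymethoxy)phenyl]lithium | [Li]c1c(OCOC)cc(OC)cc1OCOC | intermediate
7 | 5-methoxy-1,3-bis(methoxymethoxy)-2-[(2R)-lavandulyl]benzene | C=C(C)[C@H](CC=C(C)C)Cc1c(OCOC)cc(OC)cc1OCOC | intermediate
8 | {6-methoxy-2,4-bis(methoxymethoxy)-3-[(2R)-lavandulyl]phenyl}lithium | C=C(C)[C@H](CC=C(C)C)Cc1c(OCOC)cc(OC)c([Li])c1OCOC | intermediate
9 | lithium (dimethylamino){6-methoxy-2,4-bis(methoxymethoxy)-3-[(2R)-lavandulyl]phenyl}methanolate (both epimers at the hemiaminal carbon) | C=C(C)[C@H](CC=C(C)C)Cc1c(OCOC)cc(OC)c(C(O[Li])N(C)C)c1OCOC | intermediate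
10 | 6-methoxy-2,4-bis(methoxymethoxy)-3-[(2R)-lavandulyl]benzaldehyde | C=C(C)[C@H](CC=C(C)C)Cc1c(OCOC)cc(OC)c(C=O)c1OCOC | intermediate
11 | 2-{6-methoxy-2,4-bis(methoxymethoxy)-3-[(2R)-lavandulyl]phenyl}-1,3-dithiane | C=C(C)[C@H](CC=C(C)C)Cc1c(OCOC)cc(OC)c(C2SCCCS2)c1OCOC | intermediate
12 | 4-(1,3-dithian-2-yl)-5-methoxy-2-[(2R)-lavandulyl]benzene-1,3-diol | C=C(C)[C@H](CC=C(C)C)Cc1c(O)cc(OC)c(C2SCCCS2)c1O | intermediate
13 | 2-hydroxy-4-methoxybenzaldehyde | COc1ccc(C=O)c(O)c1 | starting material
14 | 4-methoxy-2-[(methylsulfanyl)methoxy]benzaldehyde | COc1ccc(C=O)c(OCSC)c1 | intermediate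
15 | rac-2-{4-methoxy-2-[(methylsulfanyl)methoxy]phenyl}oxirane | COc1ccc(C2CO2)c(OCSC)c1 | intermediate
16 | (2S)-2-{4-methoxy-2-[(methylsulfanyl)methoxy]phenyl}oxirane | COc1ccc([C@H]2CO2)c(OCSC)c1 | intermediate
17 | trilithium salt of 12: 2-lithio-1,3-dithian-2-yl carbanion with both phenols as lithium phenoxides | C=C(C)[C@H](CC=C(C)C)Cc1c(O[Li])cc(OC)c(C2([Li])SCCCS2)c1O[Li] | intermediate
18 | (1R)-2-{2-[2,4-dihydroxy-6-methoxy-3-((2R)-lavandulyl)phenyl]-1,3-dithian-2-yl}-1-{4-methoxy-2-[(methylsulfanyl)methoxy]phenyl}ethan-1-ol | C=C(C)[C@H](CC=C(C)C)Cc1c(O)cc(OC)c(C2(C[C@@H](O)c3ccc(OC)cc3OCSC)SCCCS2)c1O | intermediate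
19 | (2S)-5-methoxy-2-{4-methoxy-2-[(methylsulfanyl)methoxy]phenyl}-8-[(2R)-lavandulyl]-2,3-dihydrospiro[chromene-4,2'-[1,3]dithian]-7-ol | C=C(C)[C@H](CC=C(C)C)Cc1c(O)cc(OC)c2c1O[C@H](c1ccc(OC)cc1OCSC)CC21SCCCS1 | intermediate
20 | (2S)-7-hydroxy-2-(2-hydroxy-4-methoxyphenyl)-5-methoxy-8-[(2R)-5-methyl-2-(prop-1-en-2-yl)hex-4-en-1-yl]-2,3-dihydro-4H-chromen-4-one | C=C(C)[C@H](CC=C(C)C)Cc1c(O)cc(OC)c2c1O[C@H](c1ccc(OC)cc1O)CC2=O | target

**Totals.** 12 steps in all; the longest linear sequence is 8 steps (1, 2, 4, 5, 6, 10, 11, 12).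

**The three steps most likely to fail**

Step 10. The trianion may form incompletely or be poorly soluble, because the two phenoxides lower the acidity of the dithiane C–H. The fallback sets out from 12 and comes back at 18. Both phenols are masked with 2-(trimethylsilyl)ethoxymethyl chloride and i-Pr2NEt to give 2-{6-methoxy-3-[(2R)-lavandulyl]-2,4-bis{[2-(trimethylsilyl)ethoxy]methoxy}phenyl}-1,3-dithiane F3. Ordinary mono-lithiation (n-BuLi, THF, −30 °C) and opening of 16 then gives the bis-SEM (1R)-carbinol F4. TBAF in DMPU at 60 °C removes both SEM groups under basic conditions that do not ionise the benzylic carbinol and delivers 18.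

Step 11. The carbinol is benzylic to a 2,4-dioxygenated ring, so ionisation of the oxyphosphonium could erode the inversion and give some (2R)-epimer. The fallback sets out from 18 and comes back at 20. MeI/CaCO3 in aqueous MeCN first unmasks the ketone and the phenol to give (3R)-1-{2,4-dihydroxy-6-methoxy-3-[(2R)-lavandulyl]phenyl}-3-hydroxy-3-(2-hydroxy-4-methoxyphenyl)propan-1-one F5. Mild dehydration (pyridinium p-toluenesulfonate, toluene, 60 °C) gives (E)-1-{2,4-dihydroxy-6-methoxy-3-[(2R)-lavandulyl]phenyl}-3-(2-hydroxy-4-methoxyphenyl)prop-2-en-1-one F6. A cinchona-derived bifunctional thiourea (pseudoenantiomer chosen for 2S) then catalyses the intramolecular oxa-Michael addition of the 2'-phenol to give 20. Selectivity in this cyclisation is expected to be only moderate, but the two C2 epimers are diastereomers because of the (R)-lavandulyl centre. The minor one is removed by preparative HPLC and recycled through F6 with NaOAc.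

Step 4. The hindered aryllithium may cause E2 elimination of the beta-branched iodide (to a conjugated diene) instead of substitution. The fallback sets out from 5 and 3 and comes back at 7. Compound 5 is lithiated as before and quenched with I2 to give 2-iodo-5-methoxy-1,3-bis(methoxymethoxy)benzene F1. Compound 3 is treated with t-BuLi (2 equiv, Et2O, −78 °C) and then B-methoxy-9-borabicyclo[3.3.1]nonane to give lithium B-methoxy-B-[lavandulyl]-9-borabicyclo[3.3.1]nonan-9-uide F2 (same spatial arrangement, 2S by CIP). A B-alkyl Suzuki–Miyaura coupling of F1 and F2 (Pd(dppf)Cl2, aqueous K3PO4, DMF/THF, 60 °C) gives 7.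

**Further compounds**
F1 | step 4 | 2-iodo-5-methoxy-1,3-bis(methoxymethoxy)benzene | COCOc1cc(OC)cc(OCOC)c1I
F2 | step 4 | lithium B-methoxy-B-[(2S)-5-methyl-2-(prop-1-en-2-yl)hex-4-en-1-yl]-9-borabicyclo[3.3.1]nonan-9-uide | [Li+].C=C(C)[C@H](CC=C(C)C)C[B-]1(OC)C2CCCC1CCC2
F3 | step 10 | 2-{6-methoxy-3-[(2R)-lavandulyl]-2,4-bis{[2-(trimethylsilyl)ethoxy]methoxy}phenyl}-1,3-dithiane | C=C(C)[C@H](CC=C(C)C)Cc1c(OCOCC[Si](C)(C)C)cc(OC)c(C2SCCCS2)c1OCOCC[Si](C)(C)C
F4 | step 10 | (1R)-2-{2-[6-methoxy-3-((2R)-lavandulyl)-2,4-bis{[2-(trimethylsilyl)ethoxy]methoxy}phenyl]-1,3-dithian-2-yl}-1-{4-methoxy-2-[(methylsulfanyl)methoxy]phenyl}ethan-1-ol | C=C(C)[C@H](CC=C(C)C)Cc1c(OCOCC[Si](C)(C)C)cc(OC)c(C2(C[C@@H](O)c3ccc(OC)cc3OCSC)SCCCS2)c1OCOCC[Si](C)(C)C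
F5 | step 11 | (3R)-1-{2,4-dihydroxy-6-methoxy-3-[(2R)-lavandulyl]phenyl}-3-hydroxy-3-(2-hydroxy-4-methoxyphenyl)propan-1-one | C=C(C)[C@H](CC=C(C)C)Cc1c(O)cc(OC)c(C(=O)C[C@@H](O)c2ccc(OC)cc2O)c1O
F6 | step 11 | (E)-1-{2,4-dihydroxy-6-methoxy-3-[(2R)-lavandulyl]phenyl}-3-(2-hydroxy-4-methoxyphenyl)prop-2-en-1-one | C=C(C)[C@H](CC=C(C)C)Cc1c(O)cc(OC)c(C(=O)/C=C/c2ccc(OC)cc2O)c1O
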